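**Plan**

- Retrosynthesis: the free phenol and the tertiary alcohol are traced back to a TBS ether and a trisubstituted chain alkene. The cuts then follow in this order: the C2–C3 bond of the pyranone ring, the diazo group (back to a methyl ketone), the O1–C2 ether bond, and the aryl–acetyl bond.
- Enabling feature: C2 is bonded to the ring oxygen O1 and to C3, the methylene alpha to the C4 ketone of the pyranone ring. C2 can therefore begin as the methine of a secondary alkyl aryl ether and C3 as a carbenoid carbon.
- Forward: the benzene ring is acetylated and its two phenols are differentiated, the side chain is attached through O1, and the methyl ketone becomes a diazoketone. The pyranone ring (the only ring formed) then closes by C2–C3 bond formation; alkene hydration and desilylation finish the route.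
- Stereochemistry: the single stereocentre comes from (S)-sulcatol. It is inverted to (R) in the Mitsunobu etherification and carried with retention through the C–H insertion to (2R).

Key step: step 6

Assumption: the target SMILES is read as the (2R) enantiomer, and (S)-sulcatol of high enantiomeric purity is purchased.

**Route**

Step 1
Reactants: 1 2-bromo-1,4-dimethoxybenzene; 2 acetyl chloride
Product: 3 1-(4-bromo-2,5-dimethoxyphenyl)ethan-1-one
Conditions: AlCl3 (1.3 equiv), CH2Cl2, 0 °C to rt; aqueous quench
Reagents that add atoms: none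
Why: Friedel–Crafts acylation; the acylium ion should attack the position that is ortho to a methoxy group and para to bromine, the site favoured by both donors and not flanked by bromine.

Step 2
Reactants: 3 1-(4-bromo-2,5-dimethoxyphenyl)ethan-1-one
Product: 4 1-(4-bromo-2,5-dihydroxyphenyl)ethan-1-one
Conditions: BBr3 (3 equiv), CH2Cl2, −78 °C to rt; then H2O
Reagents that add atoms: none
Why: Lewis-acid cleavage of both aryl methyl ethers (BBr3 demethylation), to which the aryl ketone and the aryl bromide are inert.

Step 3
Reactants: 4 1-(4-bromo-2,5-dihydroxyphenyl)ethan-1-one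
Product: 5 1-[4-bromo-5-(tert-butyldimethylsilyloxy)-2-hydroxyphenyl]ethan-1-one
Conditions: TBSCl (1.05 equiv), imidazole, CH2Cl2, 0 °C
Reagents that add atoms: tert-butyldimethylsilyl chloride, CC(C)(C)[Si](C)(C)Cl
Why: selective phenol silylation; the 2-hydroxyl is held in an intramolecular hydrogen bond to the acetyl carbonyl, so the silyl chloride should react at the free 5-hydroxyl.

Step 4
Reactants: 5 1-[4-bromo-5-(tert-butyldimethylsilyloxy)-2-hydroxyphenyl]ethan-1-one; 6 (S)-sulcatol, (2S)-6-methylhept-5-en-2-ol
Product: 7 1-[4-bromo-5-(tert-butyldimethylsilyloxy)-2-{[(2R)-6-methylhept-5-en-2-yl]oxy}phenyl]ethan-1-one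
Conditions: PPh3, DIAD, THF, 0 °C to rt
Reagents that add atoms: none
Why: Mitsunobu etherification; the phenoxide displaces the oxyphosphonium of 6 in an SN2 step with inversion, which turns the (S)-carbinol into the (R)-configured aryl ether.

Step 5
Reactants: 7 1-[4-bromo-5-(tert-butyldimethylsilyloxy)-2-{[(2R)-6-methylhept-5-en-2-yl]oxy}phenyl]ethan-1-one
Product: 9 1-[4-bromo-5-(tert-butyldimethylsilyloxy)-2-{[(2R)-6-methylhept-5-en-2-yl]oxy}phenyl]-2-diazoethan-1-one, via trifluoroacetyl ketone 8 (not isolated)
Conditions: LiN(SiMe3)2, THF, −78 °C; CF3CO2CH2CF3; 5% aq HCl work-up; then 4-acetamidobenzenesulfonyl azide, Et3N, H2O (1 equiv), MeCN, rt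
Reagents that add atoms: 4-acetamidobenzenesulfonyl azide, CC(=O)Nc1ccc(cc1)S(=O)(=O)N=[N+]=[N-] (the two diazo nitrogens); 2,2,2-trifluoroethyl trifluoroacetate, O=C(OCC(F)(F)F)C(F)(F)F (trifluoroacetyl group of intermediate 8 only)
Why: detrifluoroacetylative Regitz diazo transfer; Claisen trifluoroacetylation of the lithium enolate gives the activated 1,3-diketone 8, which accepts the diazo group and passes its trifluoroacetyl group to the sulfonamide, while the ether stereocentre is not touched.

Step 6
Reactants: 9 1-[4-bromo-5-(tert-butyldimethylsilyloxy)-2-{[(2R)-6-methylhept-5-en-2-yl]oxy}phenyl]-2-diazoethan-1-one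
Product: 10 (2R)-7-bromo-6-(tert-butyldimethylsilyloxy)-2-methyl-2-(4-methylpent-3-en-1-yl)chroman-4-one
Conditions: Rh2(OAc)4 (1 mol %), CH2Cl2, 40 °C, slow addition of 9 (final ca. 0.01 M)
Reagents that add atoms: none
Why: Rh2(OAc)4, a dimeric divalent rhodium carboxylate, should expel N2 from 9 to give an electrophilic carbenoid at the future C3, which inserts into the tertiary C–H bond of the ether methine (future C2) through a three-centre, hydride-transfer-like transition state and so forms the C2–C3 bond. The closest known reaction type is the intramolecular carbenoid C–H insertion alpha to ether oxygen of ortho-alkoxyaryl diazoketones, which gives chroman-4-ones, together with the retentive insertion of rhodium carbenoids into tertiary C–H bonds. The pyranone ring closes by 1,6-insertion through a six-membered cyclic transition state, because the usual 1,5-mode is excluded: position 5 is O1 itself. The new quaternary stereocentre C2 is controlled by the (R)-methine of 9, since the C–C bond forms on the face from which hydrogen leaves (retention), so that (R)-9 should give (2R)-10. The step needs insertion to win over oxonium ylide formation at O1 with [1,2]-shift to a benzofuran-3-one, over attack on the chain alkene and over carbene dimerisation. This is secured by the low nucleophilicity of O1 (an aryl ether oxygen conjugated with the ortho carbonyl), by the hydridic tertiary C–H bond next to oxygen, by the alkene being reachable only through a medium ring, and by slow addition at high dilution.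

Step 7
Reactants: 10 (2R)-7-bromo-6-(tert-butyldimethylsilyloxy)-2-methyl-2-(4-methylpent-3-en-1-yl)chroman-4-one
Product: 11 (2R)-7-bromo-6-(tert-butyldimethylsilyloxy)-2-(4-hydroxy-4-methylpentyl)-2-methylchroman-4-one
Conditions: Co(acac)2 (20 mol %), PhSiH3, O2 (1 atm), THF, rt
Reagents that add atoms: dioxygen, O=O
Why: Mukaiyama hydration; a cobalt hydride delivers a hydrogen atom to the less substituted alkene carbon, the tertiary radical is trapped by O2 and the peroxide is reduced by the silane in the flask, which gives the Markovnikov tertiary alcohol under neutral conditions that leave C2, the ketone, the aryl bromide and the silyl ether alone.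

Step 8
Reactants: 11 (2R)-7-bromo-6-(tert-butyldimethylsilyloxy)-2-(4-hydroxy-4-methylpentyl)-2-methylchroman-4-one
Product: 12 (2R)-7-bromo-6-hydroxy-2-(4-hydroxy-4-methylpentyl)-2-methylchroman-4-one
Conditions: Bu4NF, AcOH (1.2 equiv), THF, 0 °C
Reagents that add atoms: none
Why: fluoride-mediated cleavage of the aryl silyl ether; the acetic acid buffer keeps the medium from turning basic, so that retro-oxa-Michael opening of the pyranone ring, which would racemise C2, should not occur.

**Compound list**

1 | 2-bromo-1,4-dimethoxybenzene | COc1ccc(OC)c(Br)c1 | starting material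
2 | acetyl chloride | CC(Cl)=O | starting material
3 | 1-(4-bromo-2,5-dimethoxyphenyl)ethan-1-one | CC(=O)c1cc(OC)c(Br)cc1OC | intermediate
4 | 1-(4-bromo-2,5-dihydroxyphenyl)ethan-1-one | CC(=O)c1cc(O)c(Br)cc1O | intermediate
5 | 1-[4-bromo-5-(tert-butyldimethylsilyloxy)-2-hydroxyphenyl]ethan-1-one | CC(=O)c1cc(O[Si](C)(C)C(C)(C)C)c(Br)cc1O | intermediate
6 | (S)-sulcatol, (2S)-6-methylhept-5-en-2-ol | C[C@H](O)CCC=C(C)C | starting material
7 | 1-[4-bromo-5-(tert-butyldimethylsilyloxy)-2-{[(2R)-6-methylhept-5-en-2-yl]oxy}phenyl]ethan-1-one | CC(=O)c1cc(O[Si](C)(C)C(C)(C)C)c(Br)cc1O[C@H](C)CCC=C(C)C | intermediate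
8 | 1-[4-bromo-5-(tert-butyldimethylsilyloxy)-2-{[(2R)-6-methylhept-5-en-2-yl]oxy}phenyl]-4,4,4-trifluorobutane-1,3-dione | O=C(CC(=O)C(F)(F)F)c1cc(O[Si](C)(C)C(C)(C)C)c(Br)cc1O[C@H](C)CCC=C(C)C | intermediate
9 | 1-[4-bromo-5-(tert-butyldimethylsilyloxy)-2-{[(2R)-6-methylhept-5-en-2-yl]oxy}phenyl]-2-diazoethan-1-one | [N-]=[N+]=CC(=O)c1cc(O[Si](C)(C)C(C)(C)C)c(Br)cc1O[C@H](C)CCC=C(C)C | intermediate
10 | (2R)-7-bromo-6-(tert-butyldimethylsilyloxy)-2-methyl-2-(4-methylpent-3-en-1-yl)chroman-4-one | CC(C)=CCC[C@]1(C)CC(=O)c2cc(O[Si](C)(C)C(C)(C)C)c(Br)cc2O1 | intermediate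
11 | (2R)-7-bromo-6-(tert-butyldimethylsilyloxy)-2-(4-hydroxy-4-methylpentyl)-2-methylchroman-4-one | CC(C)(O)CCC[C@]1(C)CC(=O)c2cc(O[Si](C)(C)C(C)(C)C)c(Br)cc2O1 | intermediate
12 | (2R)-7-bromo-6-hydroxy-2-(4-hydroxy-4-methylpentyl)-2-methylchroman-4-one | CC(C)(O)CCC[C@]1(C)CC(=O)c2cc(O)c(Br)cc2O1 | target

**Step count and risks**

Total step count: 8. Longest linear sequence: 8 steps (1 to 12).

Steps most likely to fail:

1. Step 6. The carbenoid may be diverted into oxonium ylide formation at O1 followed by a [1,2]-shift, or the configuration may be partly lost if hydride transfer and C–C bond formation become stepwise. The fallback sets out from 4. A Kabbe condensation with 6-methylhept-5-en-2-one (CC(=O)CCC=C(C)C) and pyrrolidine in MeOH at reflux should give racemic 7-bromo-6-hydroxy-2-methyl-2-(4-methylpent-3-en-1-yl)chroman-4-one F1. Silylation with TBSCl and imidazole should give the racemic silyl ether F2. Preparative HPLC on a chiral stationary phase would then deliver the (2R) enantiomer, which is 10, where the route is rejoined.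

2. Step 4. Displacement of the oxyphosphonium intermediate by the hydrogen-bonded, ortho-acylated phenol may be sluggish, so that the activated alcohol eliminates instead of forming the ether. The fallback sets out from 6. Mesylation (MsCl, Et3N, CH2Cl2, 0 °C) should give (2S)-6-methylhept-5-en-2-yl methanesulfonate F3 with the carbinol configuration unchanged. O-Alkylation of phenol 5 with F3 (Cs2CO3, dry MeCN, 50 °C) is an SN2 displacement with inversion and should give 7, where the route is rejoined.

3. Step 7. The silane may over-reduce the aryl ketone, or the intermediate peroxide may be reduced incompletely, giving mixtures. The fallback sets out from 10. Epoxidation of the trisubstituted alkene (mCPBA, NaHCO3, CH2Cl2, 0 °C) should give (2R)-7-bromo-6-(tert-butyldimethylsilyloxy)-2-[2-(3,3-dimethyloxiran-2-yl)ethyl]-2-methylchroman-4-one F4 as both oxirane epimers. LiBHEt3 (THF, 0 °C) should open the oxirane at its secondary carbon and also reduce the ketone, giving (2R)-7-bromo-6-(tert-butyldimethylsilyloxy)-2-(4-hydroxy-4-methylpentyl)-2-methylchroman-4-ol F5 as both C4 epimers. Dess–Martin periodinane (NaHCO3, CH2Cl2) oxidises only the secondary benzylic alcohol and returns to the route at 11.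

**Further compounds**

F1 | step 6 | racemic 7-bromo-6-hydroxy-2-methyl-2-(4-methylpent-3-en-1-yl)chroman-4-one | CC(C)=CCCC1(C)CC(=O)c2cc(O)c(Br)cc2O1
F2 | step 6 | racemic 7-bromo-6-(tert-butyldimethylsilyloxy)-2-methyl-2-(4-methylpent-3-en-1-yl)chroman-4-one | CC(C)=CCCC1(C)CC(=O)c2cc(O[Si](C)(C)C(C)(C)C)c(Br)cc2O1
F3 | step 4 | (2S)-6-methylhept-5-en-2-yl methanesulfonate | C[C@H](OS(C)(=O)=O)CCC=C(C)C
F4 | step 7 | (2R)-7-bromo-6-(tert-butyldimethylsilyloxy)-2-[2-(3,3-dimethyloxiran-2-yl)ethyl]-2-methylchroman-4-one, both oxirane epimers | CC1(C)OC1CC[C@]1(C)CC(=O)c2cc(O[Si](C)(C)C(C)(C)C)c(Br)cc2O1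
F5 | step 7 | (2R)-7-bromo-6-(tert-butyldimethylsilyloxy)-2-(4-hydroxy-4-methylpentyl)-2-methylchroman-4-ol, both C4 epimers | CC(C)(O)CCC[C@]1(C)CC(O)c2cc(O[Si](C)(C)C(C)(C)C)c(Br)cc2O1
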